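# Target: synthesis plan through an eight-to-seven epoxy-alcohol ring contraction

## The problem

The target is a cis-fused hydroazulene in which a 4-methylcyclopentene (C1, C2, C3=C4, C5) shares the C1–C5 bond with a cycloheptane (C1, C10, C9, C8, C7, C6, C5) that carries an exocyclic methylene at C10 (its CH2 is C18), a secondary hydroxyl at C6 and, at C7, a tetrahydrofuran (O, C11, C12, C13, C14) with a quaternary methyl-bearing C11 and a 2-acetoxyprop-2-yl group (C15) on C14. The hydrogens at C1, C5, C6 and C7 lie on one face (β below), so the C6 hydroxyl and the C7–C11 bond are cis on the α face, and C11 and C14 add two stereocentres outside the bicycle. The cis fusion is secure only while C1 and C5 sit in a small bicycle, C6 and C7 are best set in one event, the C6 hydroxyl can then steer C11 through a chelate, and C14 is too remote for substrate control and needs a reagent or a chiral building block. Late reagents are limited by four groups: the 1,1-disubstituted C10 alkene isomerises under acid and would interfere in ring-closing metathesis, the C3=C4 alkene is electron-rich, the β-oxygenated C6–C7–C11 array is open to retro-aldol cleavage or dehydration, and the tertiary acetate is lost with hot base or strong acid. The feature that makes the key step possible is that O–C6, C7 and the oxygenated C11 form an aldol-type 1,3-dioxygen pattern with the C6 hydroxyl and the C7–C11 bond cis. If C11 is counted into the carbocycle, the cycloheptane becomes a cyclooctane carrying a 2,3-epoxy alcohol (C11 carbinol, C6–C7 cis-epoxide). Its rearrangement, with C8 shifting from C11 to C7, returns the seven-membered ring, both ring stereocentres and a C11 carbonyl from which the tetrahydrofuran can be built.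

## Retrosynthesis

**Acetate last (33 → 30).** Only the C15–O acyl bond is cut: the tertiary acetate of 33 is put on at the end, through silyl ether 32 and its alcohol 31. The C6 hydroxyl of diol 30 has to be masked for this, because a secondary alcohol would acylate first.

**Tetrahydrofuran and C11 (30 → 28).** Two bonds are cut, O–C14 and C11–CH3. Forward, a methyl Grignard reagent adds to epoxy ketone 28 and the new C11 hydroxyl opens the C14–C15 epoxide of 29 in the 5-exo mode with inversion at C14. The neighbouring cut, adding the C12–C16 chain to an acetyl group, was weighed against it: in the magnesium chelate between the C6 alkoxide and the C11 carbonyl the open face is the one turned away from the carbocycle (the side of H7), and a nucleophile entering there takes the position that the methyl group has in the target. The methyl group must therefore be the nucleophile and the chain must already be on the ketone. 28 lacks the ring and the C11 stereocentre and carries C14 as a preformed epoxide; the forward step needs chelation control and 5-exo selectivity.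

**C12–C13 (28 → 22 + 26).** The acetyl methyl of 22 becomes C12 by alkylation of its kinetic enolate with epoxy iodide 26. The iodide comes from prenol 24 through glycidol 25 by asymmetric epoxidation, so C14 is under reagent control. The C6 hydroxyl is masked as a trimethylsilyl ether (23, 27) for the enolate step only.

**Key disconnection (22 → 21, from 20).** The C7–C8 bond is cut and C8 is reconnected to C11, so that the C11 carbonyl becomes a tertiary carbinol and the C6 hydroxyl with the C7 centre become a cis-epoxide. This cut replaces two stereocentres by one alkene face and leads to a ring that metathesis can close, whereas a direct seven-membered aldol closure would set neither centre reliably and would be reversible. The forward step needs the ring bond C11–C8 to migrate instead of the methyl group, anti to the C7–O bond. Silyl ether 21 is preferred to the free alcohol 20 because it is the better donor for an alkyl shift.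

**Epoxide and methylene (20 → 19 → 18).** The α-epoxide comes from hydroxyl-directed epoxidation of allylic alcohol 19, so the α-hydroxyl at C11 decides C6 and C7. The C10 methylene comes from ketone 18; it cannot be present earlier, because a C10 methylene and the C11 vinyl group would close a cyclopentene by metathesis.

**Eight-membered ring (18 → 17).** The C6=C7 bond is cut (ring-closing metathesis of two vinyl groups). The ring size forces the Z geometry, and 17 is a monocyclic cis-1,2-disubstituted cyclopentene.

**cis-Vinyl and acyl groups (17 → 15, through 16).** A vinyl group at C5 cis to an acyl group at C1 cannot be made by sequential enolate chemistry, which gives trans. The retro-Grob step reconnects C10 to the vinyl CH2 (called Cx) and returns oxygen to C6, which gives the cis-bicyclo[3.3.0]octane triol 15, where the cis relation is enforced by ring strain.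

**Chain and C11 (14 → 13 + 7).** The C9–C10 bond is cut (organocerium addition to ketone 13). Iodide 7 carries C11 with its configuration from (R)-linalool 1, through 2, 4 and 5; vinyl addition to an acyclic methyl ketone would give no control at C11.

**Cyclopentene (13 → 11 → 10 → 9 → 8).** Ring A is closed at C3=C4 by metathesis of an allyl group on C1 and an isopropenyl group on C5. C5–C4 comes from a cuprate addition anti to the silyloxy group of 10, and C1–C2 from a Stille coupling of iodoenone 9, made from silyloxycyclopentenone 8. C1 is kept sp2 as a silyl enol ether (11, 12) until the ring is closed, so the trans ketone never forms. The C4 oxygen of 8 becomes the leaving group at C6 in the fragmentation.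

## Roads not taken

Alternative 1: oxonium ylide [2,3] shift. The cut is C7–C11 together with O–C11. Forward, a copper carbenoid at C11, generated with Cu(acac)2, is trapped by an allyl ether oxygen on C14 and the allyl group shifts from oxygen to C11, which gives the 2,5-trans tetrahydrofuran-3-one A1 with quaternary C11 and the C7 centre. Its merit is that the side ring and three stereocentres (C7, C11, C14) arise in one well-precedented step; in this respect it is better than the chosen plan, which needs an alkylation, a chelation-controlled addition and an epoxide opening for the same part. Its weak points are that the C12 carbonyl of A1 must be removed next to a quaternary centre and that the whole hydroazulene is still missing: C6 has to be set by acyclic induction from C7, and the seven-membered ring and the cis fusion must be built afterwards from a vinyl and an oxymethyl handle. The chosen plan is weaker on the tetrahydrofuran; it sets against this that C6 and C7 come from one stereospecific event and that C1 and C5 are fixed by ring strain.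

Alternative 2: transannular epoxide–allylsilane closure of a cyclodecene. The cut is C1–C5. Forward, a Lewis acid (SnCl4 or BF3·OEt2) opens a C4–C5 epoxide, C1 of an allylsilane attacks C5 with inversion, and loss of silicon leaves C10=C18; the product is A2, a hydroazulene C4 tertiary alcohol. Both rings, the ring fusion and the exocyclic methylene arise in one step from a substrate that already carries the side ring, so in step count for the ring system this road is clearly better. Its weak points are that a ten-membered ring with a geometrically defined allylsilane, a trisubstituted epoxide and the C6 and C7 centres has to be made first, that the fusion geometry depends on which conformer of the macrocycle reacts, and that A2 must still be dehydrated regioselectively to C3=C4 in the presence of the exocyclic alkene and the tertiary acetate. The chosen plan is longer, but each of its stereochemical outcomes follows from a rule (anti cuprate addition, ring strain, directed epoxidation, anti migration) and not from macrocycle conformation.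

Alternative 3: vinylcyclopropane-to-cyclopentene expansion. The cut is C1–C2. Forward, zerovalent nickel (Ni(cod)2 with an N-heterocyclic carbene) or heat cleaves the C1–C4 bond of a ketone-activated vinylcyclopropane on a cycloheptanone and bonds C1 to the vinyl terminus; the product is the hydroazulen-10-one A3. The methylcyclopentene with the alkene in the right place forms in one catalytic step, against four steps in the chosen plan, and the C10 ketone is ready for methylenation. Its weak points are that C6 of A3 is epimeric to the target and must be inverted through the ketone, that C7 carries nothing, so the side chain has to be introduced next to C6 with uncertain facial control, that C1 is epimerisable next to the ketone, and that the stereodefined bicyclic vinylcyclopropane is itself a multi-step target. This road is better for ring A and worse for C6, C7 and C11, which the chosen key step delivers together.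

Key step: step 16

Remark on numbering: atom locants are those defined under "The problem"; Cx is the ring methylene of 8 that ends as the terminal vinyl carbon of 17; α is the face opposite H1 and H5.
Remark on C10: the carbinol configuration at C10 in 14–16 is drawn for attack on the convex face; it is of no consequence, because C10 becomes a carbonyl carbon in step 11.

## Steps

Step 1
Reactants: 1 (R)-(−)-linalool
Product: 2 (R)-triethyl[(3,7-dimethylocta-1,6-dien-3-yl)oxy]silane
Conditions: TESOTf, 2,6-lutidine, CH2Cl2, −78 to 0 °C
Reagents that add atoms: triethylsilyl trifluoromethanesulfonate, CC[Si](CC)(CC)OS(=O)(=O)C(F)(F)F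
Why: Silyl triflate silylation of a tertiary alcohol; the stereocentre (future C11) is not touched.

Step 2
Reactants: 2 (R)-triethyl[(3,7-dimethylocta-1,6-dien-3-yl)oxy]silane
Product: 4 (R)-4-methyl-4-(triethylsilyloxy)hex-5-enal, via epoxide 3 (not isolated)
Conditions: mCPBA, NaHCO3, CH2Cl2, 0 °C; then H5IO6, THF–Et2O, 0 °C
Reagents that add atoms: 3-chloroperoxybenzoic acid, OOC(=O)c1cccc(Cl)c1
Why: The electron-rich trisubstituted alkene is epoxidised in preference to the vinyl group, which is deactivated by the allylic oxygen; periodic acid cleaves the epoxide to the aldehyde and acetone.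

Step 3
Reactants: 4 (R)-4-methyl-4-(triethylsilyloxy)hex-5-enal
Product: 5 (R)-4-methyl-4-(triethylsilyloxy)hex-5-enoic acid
Conditions: NaClO2, NaH2PO4, 2-methylbut-2-ene, t-BuOH–H2O, 0 °C to rt
Reagents that add atoms: sodium chlorite, [Na+].[O-]Cl=O
Why: Pinnick oxidation; the scavenger keeps hypochlorous acid from the vinyl group.

Step 4
Reactants: 5 (R)-4-methyl-4-(triethylsilyloxy)hex-5-enoic acid
Product: 7 (R)-5-iodo-3-methyl-3-(triethylsilyloxy)pent-1-ene, via Barton ester 6 (not isolated)
Conditions: N-hydroxypyridine-2-thione, DCC, DMAP (cat.), CH2Cl2, dark, 0 °C to rt; then CHI3, benzene, hν (tungsten lamp)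
Reagents that add atoms: iodoform, IC(I)I
Why: Barton decarboxylative iodination; the primary radical formed on loss of CO2 takes iodine from iodoform faster than it can add to the vinyl group, since both the 4-exo and the 5-endo closure of a pent-4-enyl radical are slow, and the neutral conditions spare the silyl ether.

Step 5
Reactants: 8 (S)-4-(tert-butyldimethylsilyloxy)cyclopent-2-en-1-one
Product: 9 (S)-4-(tert-butyldimethylsilyloxy)-2-iodocyclopent-2-en-1-one
Conditions: I2, pyridine, CH2Cl2, 0 °C to rt
Reagents that add atoms: iodine, II
Why: α-Iodination of an enone by pyridine addition, iodination and elimination; the silyloxy stereocentre is not involved.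

Step 6
Reactants: 9 (S)-4-(tert-butyldimethylsilyloxy)-2-iodocyclopent-2-en-1-one
Product: 10 (S)-2-allyl-4-(tert-butyldimethylsilyloxy)cyclopent-2-en-1-one
Conditions: allylSnBu3, Pd2(dba)3 (cat.), AsPh3, CuI, NMP, rt
Reagents that add atoms: allyltributylstannane, C=CC[Sn](CCCC)(CCCC)CCCC
Why: Stille coupling of an α-iodoenone on zerovalent palladium forms C1–C2; the neutral conditions avoid β-elimination of the silyloxy group and isomerisation of the skipped diene.

Step 7
Reactants: 10 (S)-2-allyl-4-(tert-butyldimethylsilyloxy)cyclopent-2-en-1-one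
Product: 11 (3S,4S)-2-allyl-4-(tert-butyldimethylsilyloxy)-3-(prop-1-en-2-yl)-1-(trimethylsilyloxy)cyclopent-1-ene
Conditions: isopropenylMgBr, CuBr·SMe2 (20 mol%), TMSCl, THF, −78 °C; Et3N
Reagents that add atoms: isopropenylmagnesium bromide, C=C(C)[Mg]Br; chlorotrimethylsilane, C[Si](C)(C)Cl
Why: Copper-catalysed conjugate addition anti to the silyloxy group sets C5 and forms C5–C4; trapping the enolate as its silyl ether keeps C1 sp2, so no trans-2,3-disubstituted ketone can form.

Step 8
Reactants: 11 (3S,4S)-2-allyl-4-(tert-butyldimethylsilyloxy)-3-(prop-1-en-2-yl)-1-(trimethylsilyloxy)cyclopent-1-ene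
Product: 13 (3S,3aR,6aR)-3-(tert-butyldimethylsilyloxy)-4-methyl-3,3a,6,6a-tetrahydropentalen-1(2H)-one, via bicyclic silyl enol ether 12 (not isolated)
Conditions: RuCl2(=CHPh)(PCy3)(SIMes) (second-generation Grubbs catalyst, SIMes = 1,3-dimesitylimidazolidin-2-ylidene, 5 mol%), CH2Cl2, 40 °C; then 1 M aq. citric acid, THF, 0 °C
Reagents that add atoms: none
Why: Ring-closing metathesis of the allyl and isopropenyl groups closes ring A at C3=C4, with the tetrasubstituted enol ether a bystander; hydrolysis protonates C1 from the convex face and only the cis-fused ketone is accessible because the trans-fused bicyclo[3.3.0]octanone is strained.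

Step 9
Reactants: 13 (3S,3aR,6aR)-3-(tert-butyldimethylsilyloxy)-4-methyl-3,3a,6,6a-tetrahydropentalen-1(2H)-one; 7 (R)-5-iodo-3-methyl-3-(triethylsilyloxy)pent-1-ene
Product: 14 (1S,3S,3aR,6aR)-3-(tert-butyldimethylsilyloxy)-4-methyl-1-[(3R)-3-methyl-3-(triethylsilyloxy)pent-4-en-1-yl]-1,2,3,3a,6,6a-hexahydropentalen-1-ol
Conditions: 7, t-BuLi (2.1 equiv), Et2O–pentane, −78 °C; CeCl3, THF, −78 °C; then 13, −78 °C; aq. NH4Cl
Reagents that add atoms: none
Why: Iodine–lithium exchange and transmetalation give an organocerium reagent that adds to the enolisable β-silyloxy ketone without enolisation or elimination, forming C9–C10; exchange at −78 °C in ether keeps the 1,4 oxygen-to-carbon silyl shift slow.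

Step 10
Reactants: 14 (1S,3S,3aR,6aR)-3-(tert-butyldimethylsilyloxy)-4-methyl-1-[(3R)-3-methyl-3-(triethylsilyloxy)pent-4-en-1-yl]-1,2,3,3a,6,6a-hexahydropentalen-1-ol
Product: 15 (1S,3S,3aR,6aR)-1-[(3R)-3-hydroxy-3-methylpent-4-en-1-yl]-4-methyl-1,2,3,3a,6,6a-hexahydropentalene-1,3-diol
Conditions: Bu4NF, THF, 0 °C to rt
Reagents that add atoms: none
Why: Fluoride cleaves both silyl ethers; the triol has one secondary hydroxyl (C6) and two tertiary ones.

Step 11
Reactants: 15 (1S,3S,3aR,6aR)-1-[(3R)-3-hydroxy-3-methylpent-4-en-1-yl]-4-methyl-1,2,3,3a,6,6a-hexahydropentalene-1,3-diol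
Product: 17 (R)-4-hydroxy-4-methyl-1-[(1R,2R)-3-methyl-2-vinylcyclopent-3-en-1-yl]hex-5-en-1-one, via mesylate 16 (not isolated)
Conditions: MsCl, pyridine, CH2Cl2, −10 °C; then KOt-Bu, THF, 0 °C, short reaction time
Reagents that add atoms: none
Why: Only the secondary hydroxyl is mesylated; the C10 alkoxide then expels the mesylate with cleavage of the C10–Cx bond (Grob fragmentation of a 1,3-diol monosulfonate), giving the C10 ketone and the C5 vinyl group. The exo mesylate can take a pseudo-equatorial position close to anti-periplanar to the breaking ring bond, and C1 and C5 are not touched, so the cis relation is kept. In the basic medium the C11 alkoxide can add to the new ketone as a five-membered hemiketal alkoxide, which together with the short reaction time should limit enolisation at C1.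

Step 12
Reactants: 17 (R)-4-hydroxy-4-methyl-1-[(1R,2R)-3-methyl-2-vinylcyclopent-3-en-1-yl]hex-5-en-1-one
Product: 18 (1R,5R,11R,6Z)-11-hydroxy-4,11-dimethyl-cis-bicyclo[6.3.0]undeca-3,6-dien-10-one
Conditions: RuCl2(=CH-C6H4-2-O-i-Pr)(SIMes) (second-generation Hoveyda–Grubbs catalyst, 10 mol%), CH2Cl2 (2 mM), 40 °C
Reagents that add atoms: none
Why: Ring-closing metathesis of the two vinyl groups forms C6=C7; closure is helped by the cis substituents on the cyclopentene, the free allylic hydroxyl and the quaternary C11, the trisubstituted ring alkene is inert, and the ring size enforces Z.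

Step 13
Reactants: 18 (1R,5R,11R,6Z)-11-hydroxy-4,11-dimethyl-cis-bicyclo[6.3.0]undeca-3,6-dien-10-one
Product: 19 (1R,5R,11R,6Z)-4,11-dimethyl-10-methylene-cis-bicyclo[6.3.0]undeca-3,6-dien-11-ol
Conditions: Cp2TiMe2 (3 equiv), toluene–THF, 65 °C, dark
Reagents that add atoms: bis(cyclopentadienyl)dimethyltitanium (Cp2TiMe2), C[Ti](C)(C1C=CC=C1)C1C=CC=C1
Why: Petasis methylenation is non-basic, so C1 next to the ketone is not epimerised, and with excess reagent it tolerates the free tertiary alcohol and its transannular hemiketal equilibrium; it is placed after ring closure because a C10 methylene would close a cyclopentene with the C11 vinyl group.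

Step 14
Reactants: 19 (1R,5R,11R,6Z)-4,11-dimethyl-10-methylene-cis-bicyclo[6.3.0]undeca-3,6-dien-11-ol
Product: 20 (1R,5R,6S,7S,11R)-6α,7α-epoxy-4,11-dimethyl-10-methylene-cis-bicyclo[6.3.0]undec-3-en-11-ol
Conditions: VO(acac)2 (5 mol%), t-BuOOH (1.2 equiv), CH2Cl2, 0 °C
Reagents that add atoms: tert-butyl hydroperoxide, CC(C)(C)OO
Why: Hydroxyl-directed epoxidation through the vanadate ester delivers oxygen syn to the α-hydroxyl at C11, as is the rule for cyclooct-2-enols, and sets C6 and C7. The allylic alkene reacts far faster than the bishomoallylic C10 methylene and the undirected C3=C4.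

Step 15
Reactants: 20 (1R,5R,6S,7S,11R)-6α,7α-epoxy-4,11-dimethyl-10-methylene-cis-bicyclo[6.3.0]undec-3-en-11-ol
Product: 21 (1R,5R,6S,7S,11R)-6α,7α-epoxy-4,11-dimethyl-10-methylene-11-(trimethylsilyloxy)-cis-bicyclo[6.3.0]undec-3-ene (trimethylsilyl ether of 20 at the C11 oxygen)
Conditions: N-(trimethylsilyl)imidazole, CH2Cl2, rt
Reagents that add atoms: N-(trimethylsilyl)imidazole, C[Si](C)(C)n1ccnc1
Why: Neutral silylation of the hindered tertiary alcohol; no acid is present that could open the epoxide early.

Step 16
Reactants: 21 (1R,5R,6S,7S,11R)-6α,7α-epoxy-4,11-dimethyl-10-methylene-11-(trimethylsilyloxy)-cis-bicyclo[6.3.0]undec-3-ene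
Product: 22 (1R,5R,6S,7R)-7-acetyl-4-methyl-10-methylene-cis-bicyclo[5.3.0]dec-3-en-6-ol
Conditions: TiCl4 (1.1 equiv), CH2Cl2, −78 °C, 15 min; aq. NaHCO3
Reagents that add atoms: none
Why: TiCl4 binds the epoxide oxygen and weakens C7–O, the bond next to the donor carbon C11. The ring bond C11–C8 shifts to C7 as the silyloxy lone pair forms the C11 carbonyl; chloride removes silicon, so the step is irreversible, and the titanium aldolate gives 22 on work-up. This is the Lewis-acid rearrangement of 2,3-epoxy alcohol silyl ethers to β-hydroxy ketones (semipinacol), here in its ring-contracting mode. The cycloheptane is closed by a 1,2-alkyl shift that contracts the eight-membered ring, not by an end-to-end cyclisation. C7 is the new stereocentre: C8 arrives anti to the leaving oxygen, C7 is inverted, and because the epoxide is cis the C6 hydroxyl and the acetyl group end up cis (6S,7R). The step needs C8 to migrate and not the methyl group, and C7–O to open and not C6–O. The first rests on the higher migratory aptitude of a primary alkyl group, the strain released on going from eight to seven ring atoms and the anti-periplanar alignment open to the ring bond; the second on the donor at C11, which assists only the adjacent C–O bond. The silyl ether is used instead of the free alcohol because a free hydroxyl is a poor donor for alkyl shifts and ties up the Lewis acid.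

Step 17
Reactants: 22 (1R,5R,6S,7R)-7-acetyl-4-methyl-10-methylene-cis-bicyclo[5.3.0]dec-3-en-6-ol
Product: 23 (1R,5R,6S,7R)-7-acetyl-4-methyl-10-methylene-6-(trimethylsilyloxy)-cis-bicyclo[5.3.0]dec-3-ene (trimethylsilyl ether of 22 at the C6 oxygen)
Conditions: TMSCl, imidazole, CH2Cl2, 0 °C
Reagents that add atoms: chlorotrimethylsilane, C[Si](C)(C)Cl
Why: The β-hydroxyl is masked so that the next step does not pass through a β-alkoxide enolate, which could undergo retro-aldol ring opening.

Step 18
Reactants: 24 3-methylbut-2-en-1-ol (prenol)
Product: 25 [(2S)-3,3-dimethyloxiran-2-yl]methanol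
Conditions: Ti(O-i-Pr)4 (cat.), L-(+)-diisopropyl tartrate (cat.), t-BuOOH, 4 Å molecular sieves, CH2Cl2, −20 °C
Reagents that add atoms: tert-butyl hydroperoxide, CC(C)(C)OO
Why: Sharpless asymmetric epoxidation; the L-(+)-tartrate catalyst delivers oxygen to the face that gives the (S)-epoxide (future C14).

Step 19
Reactants: 25 [(2S)-3,3-dimethyloxiran-2-yl]methanol
Product: 26 (2R)-2-(iodomethyl)-3,3-dimethyloxirane
Conditions: I2, PPh3, imidazole, CH2Cl2, 0 °C
Reagents that add atoms: iodine, II
Why: Appel-type iodination of the primary alcohol; the epoxide carbon is not touched and the descriptor changes only through the priority of iodine.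

Step 20
Reactants: 23 (1R,5R,6S,7R)-7-acetyl-4-methyl-10-methylene-6-(trimethylsilyloxy)-cis-bicyclo[5.3.0]dec-3-ene; 26 (2R)-2-(iodomethyl)-3,3-dimethyloxirane
Product: 28 (1R,5R,6S,7R)-7-{3-[(2S)-3,3-dimethyloxiran-2-yl]propanoyl}-4-methyl-10-methylene-cis-bicyclo[5.3.0]dec-3-en-6-ol, via alkylated silyl ether 27 (not isolated)
Conditions: LiN(i-Pr)2 (LDA, 1.1 equiv), THF, −78 °C; then 26, DMPU, −78 to −30 °C; then Bu4NF, AcOH, THF, 0 °C
Reagents that add atoms: none
Why: Kinetic deprotonation takes the methyl group, not the hindered C7–H, and the enolate displaces the primary iodide (enolate alkylation, C12–C13); the trisubstituted epoxide is the slower electrophile, and buffered fluoride then frees the C6 hydroxyl.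

Step 21
Reactants: 28 (1R,5R,6S,7R)-7-{3-[(2S)-3,3-dimethyloxiran-2-yl]propanoyl}-4-methyl-10-methylene-cis-bicyclo[5.3.0]dec-3-en-6-ol
Product: 30 deacetyl derivative of the target (1R,5R,6S,7R,11R,14R), via epoxy diol 29 (not isolated)
Conditions: MeMgBr (4 equiv), CH2Cl2–Et2O, −78 °C; aq. NH4Cl; then CSA (10 mol%), CH2Cl2, 0 °C
Reagents that add atoms: methylmagnesium bromide, C[Mg]Br
Why: The magnesium alkoxide of the C6 hydroxyl chelates the ketone (six-membered 1,3-chelate, cis-fused to the cycloheptane) and the methyl group adds to its convex face, the side of H7, which gives 11R. Acid then lets the C11 hydroxyl open the epoxide at C14 in the 5-exo mode with inversion (14R), closing the tetrahydrofuran and freeing the C15 hydroxyl. The 5-exo path is the usual course of acid-catalysed closures of 4,5-epoxy alcohols with a dimethyl-substituted terminus, as in the furanoid linalool oxides, and the C6 hydroxyl could only close a seven-membered ring.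

Step 22
Reactants: 30 deacetyl derivative of the target (1R,5R,6S,7R,11R,14R)
Product: 31 6-O-triethylsilyl ether of 30
Conditions: TESCl, imidazole, DMF, 0 °C to rt
Reagents that add atoms: chlorotriethylsilane, CC[Si](Cl)(CC)CC
Why: The secondary C6 hydroxyl is silylated and the tertiary C15 hydroxyl is not under these conditions.

Step 23
Reactants: 31 6-O-triethylsilyl ether of 30
Product: 32 6-O-triethylsilyl derivative of the target
Conditions: Ac2O, DMAP, Et3N, CH2Cl2, 40 °C
Reagents that add atoms: acetic anhydride, CC(=O)OC(C)=O
Why: DMAP-catalysed acylation of the tertiary alcohol, possible now that the only other hydroxyl is masked.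

Step 24
Reactants: 32 6-O-triethylsilyl derivative of the target
Product: 33 target
Conditions: HF·pyridine, pyridine, THF, 0 °C
Reagents that add atoms: none
Why: Buffered fluoride cleaves the silyl ether without touching the tertiary acetate, the tetrahydrofuran or the exocyclic alkene.

## Compound list

1 | (R)-(−)-linalool, (3R)-3,7-dimethylocta-1,6-dien-3-ol | C=C[C@](C)(O)CCC=C(C)C | starting material
2 | (R)-triethyl[(3,7-dimethylocta-1,6-dien-3-yl)oxy]silane | C=C[C@](C)(O[Si](CC)(CC)CC)CCC=C(C)C | intermediate
3 | 6,7-epoxide of 2 (both epimers at the epoxide CH) | C=C[C@](C)(O[Si](CC)(CC)CC)CCC1OC1(C)C | intermediate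
4 | (R)-4-methyl-4-(triethylsilyloxy)hex-5-enal | C=C[C@](C)(O[Si](CC)(CC)CC)CCC=O | intermediate
5 | (R)-4-methyl-4-(triethylsilyloxy)hex-5-enoic acid | C=C[C@](C)(O[Si](CC)(CC)CC)CCC(=O)O | intermediate
6 | 2-thioxopyridin-1(2H)-yl ester (Barton ester) of 5 | C=C[C@](C)(O[Si](CC)(CC)CC)CCC(=O)On1ccccc1=S | intermediate
7 | (R)-5-iodo-3-methyl-3-(triethylsilyloxy)pent-1-ene | C=C[C@](C)(O[Si](CC)(CC)CC)CCI | intermediate
8 | (S)-4-(tert-butyldimethylsilyloxy)cyclopent-2-en-1-one | O=C1C=C[C@@H](O[Si](C)(C)C(C)(C)C)C1 | starting material
9 | (S)-4-(tert-butyldimethylsilyloxy)-2-iodocyclopent-2-en-1-one | O=C1C(I)=C[C@@H](O[Si](C)(C)C(C)(C)C)C1 | intermediate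
10 | (S)-2-allyl-4-(tert-butyldimethylsilyloxy)cyclopent-2-en-1-one | O=C1C(CC=C)=C[C@@H](O[Si](C)(C)C(C)(C)C)C1 | intermediate
11 | (3S,4S)-2-allyl-4-(tert-butyldimethylsilyloxy)-3-(prop-1-en-2-yl)-1-(trimethylsilyloxy)cyclopent-1-ene (3,4-trans) | C=CCC1=C(O[Si](C)(C)C)C[C@H](O[Si](C)(C)C(C)(C)C)[C@H]1C(C)=C | intermediate
12 | (3S,3aS)-3-(tert-butyldimethylsilyloxy)-4-methyl-1-(trimethylsilyloxy)-2,3,3a,6-tetrahydropentalene | C[Si](C)(C)OC1=C2CC=C(C)[C@@H]2[C@@H](O[Si](C)(C)C(C)(C)C)C1 | intermediate
13 | (3S,3aR,6aR)-3-(tert-butyldimethylsilyloxy)-4-methyl-3,3a,6,6a-tetrahydropentalen-1(2H)-one (cis-fused, silyloxy group on the convex face) | O=C1C[C@H](O[Si](C)(C)C(C)(C)C)[C@H]2C(C)=CC[C@@H]12 | intermediate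
14 | (1S,3S,3aR,6aR)-3-(tert-butyldimethylsilyloxy)-4-methyl-1-[(3R)-3-methyl-3-(triethylsilyloxy)pent-4-en-1-yl]-1,2,3,3a,6,6a-hexahydropentalen-1-ol | C=C[C@](C)(O[Si](CC)(CC)CC)CC[C@]1(O)C[C@H](O[Si](C)(C)C(C)(C)C)[C@H]2C(C)=CC[C@@H]12 | intermediate
15 | (1S,3S,3aR,6aR)-1-[(3R)-3-hydroxy-3-methylpent-4-en-1-yl]-4-methyl-1,2,3,3a,6,6a-hexahydropentalene-1,3-diol | C=C[C@](C)(O)CC[C@]1(O)C[C@H](O)[C@H]2C(C)=CC[C@@H]12 | intermediate
16 | 3-O-methanesulfonate of 15 (secondary hydroxyl) | C=C[C@](C)(O)CC[C@]1(O)C[C@H](OS(C)(=O)=O)[C@H]2C(C)=CC[C@@H]12 | intermediate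
17 | (R)-4-hydroxy-4-methyl-1-[(1R,2R)-3-methyl-2-vinylcyclopent-3-en-1-yl]hex-5-en-1-one (acyl and vinyl groups cis) | C=C[C@](C)(O)CCC(=O)[C@@H]1CC=C(C)[C@@H]1C=C | intermediate
18 | (1R,5R,11R,6Z)-11-hydroxy-4,11-dimethyl-cis-bicyclo[6.3.0]undeca-3,6-dien-10-one (locants of the text; 11-OH α) | O=C1CC[C@@](C)(O)/C=C\[C@H]2C(C)=CC[C@@H]12 | intermediate
19 | (1R,5R,11R,6Z)-4,11-dimethyl-10-methylene-cis-bicyclo[6.3.0]undeca-3,6-dien-11-ol | C=C1CC[C@@](C)(O)/C=C\[C@H]2C(C)=CC[C@@H]12 | intermediate
20 | (1R,5R,6S,7S,11R)-6α,7α-epoxy-4,11-dimethyl-10-methylene-cis-bicyclo[6.3.0]undec-3-en-11-ol (epoxide syn to the 11-OH) | C=C1CC[C@@](C)(O)[C@H]2O[C@H]2[C@H]3C(C)=CC[C@@H]13 | intermediate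
21 | 11-O-trimethylsilyl ether of 20, (1R,5R,6S,7S,11R)-6α,7α-epoxy-4,11-dimethyl-10-methylene-11-(trimethylsilyloxy)-cis-bicyclo[6.3.0]undec-3-ene | C=C1CC[C@@](C)(O[Si](C)(C)C)[C@H]2O[C@H]2[C@H]3C(C)=CC[C@@H]13 | intermediate
22 | (1R,5R,6S,7R)-7-acetyl-4-methyl-10-methylene-cis-bicyclo[5.3.0]dec-3-en-6-ol (6-OH and acetyl cis, both α) | C=C1CC[C@@H](C(C)=O)[C@@H](O)[C@H]2C(C)=CC[C@@H]12 | intermediate
23 | 6-O-trimethylsilyl ether of 22, (1R,5R,6S,7R)-7-acetyl-4-methyl-10-methylene-6-(trimethylsilyloxy)-cis-bicyclo[5.3.0]dec-3-ene | C=C1CC[C@@H](C(C)=O)[C@@H](O[Si](C)(C)C)[C@H]2C(C)=CC[C@@H]12 | intermediate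
24 | 3-methylbut-2-en-1-ol (prenol) | CC(C)=CCO | starting material
25 | [(2S)-3,3-dimethyloxiran-2-yl]methanol | OC[C@@H]1OC1(C)C | intermediate
26 | (2R)-2-(iodomethyl)-3,3-dimethyloxirane | IC[C@@H]1OC1(C)C | intermediate
27 | 6-O-trimethylsilyl ether of 28 | C=C1CC[C@@H](C(=O)CC[C@@H]3OC3(C)C)[C@@H](O[Si](C)(C)C)[C@H]2C(C)=CC[C@@H]12 | intermediate
28 | (1R,5R,6S,7R)-7-{3-[(2S)-3,3-dimethyloxiran-2-yl]propanoyl}-4-methyl-10-methylene-cis-bicyclo[5.3.0]dec-3-en-6-ol | C=C1CC[C@@H](C(=O)CC[C@@H]3OC3(C)C)[C@@H](O)[C@H]2C(C)=CC[C@@H]12 | intermediate
29 | (11R,14S)-epoxy diol: methyl adduct of 28 at C11 (C6 and C11 hydroxyls, C14–C15 epoxide) | C=C1CC[C@@H]([C@](C)(O)CC[C@@H]3OC3(C)C)[C@@H](O)[C@H]2C(C)=CC[C@@H]12 | intermediate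
30 | deacetyl derivative of the target, (1R,5R,6S,7R,11R,14R)-diol (C6 and C15 hydroxyls) | C=C1CC[C@@H]([C@@]2(C)CC[C@H](C(C)(C)O)O2)[C@@H](O)[C@H]2C(C)=CC[C@@H]12 | intermediate
31 | 6-O-triethylsilyl ether of 30 | C=C1CC[C@@H]([C@@]2(C)CC[C@H](C(C)(C)O)O2)[C@@H](O[Si](CC)(CC)CC)[C@H]2C(C)=CC[C@@H]12 | intermediate
32 | 6-O-triethylsilyl derivative of the target | C=C1CC[C@@H]([C@@]2(C)CC[C@H](C(C)(C)OC(C)=O)O2)[C@@H](O[Si](CC)(CC)CC)[C@H]2C(C)=CC[C@@H]12 | intermediate
33 | target, (1R,5R,6S,7R,11R,14R) | C=C1CC[C@@H]([C@@]2(C)CC[C@H](C(C)(C)OC(C)=O)O2)[C@@H](O)[C@H]2C(C)=CC[C@@H]12 | target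

## Step count and risks

Total step count: 24.

Longest linear sequence: 18 steps (8 → 33 through steps 5–17 and 20–24). The branch from 1 is equally long (steps 1–4, 9–17, 20–24).

Least certain steps:

1. **Step 16 (key step).** The most likely failures are a competing shift of the methyl group, capture of the activated epoxide by chloride at C6, or transannular attack of the C10 alkene on the activated epoxide before C8 has migrated.
 Fallback: it sets out from 20 and comes back at 22. The titanium halide is given up for a silyl triflate, so that no nucleophilic counter-ion is present and the product leaves the reaction as a silyl ether instead of a metal aldolate. 20 is silylated with TESOTf and 2,6-lutidine (CH2Cl2, −78 °C) to the 11-O-triethylsilyl epoxy ether F1. F1 is then treated with a substoichiometric amount of TESOTf in the presence of 2,6-di-tert-butyl-4-methylpyridine (CH2Cl2, −40 °C): silicon goes to the epoxide oxygen, C8 shifts to C7, and loss of the silyl group from the C11 oxocarbenium ion returns the promoter and leaves the ring-contracted C6 triethylsilyl ether F2. This is the silyl triflate rearrangement of epoxy silyl ethers to β-silyloxy carbonyl compounds. HF·pyridine in pyridine–THF at 0 °C then cleaves F2 to 22.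

2. **Step 20.** C-alkylation by the β-oxygenated iodide may be slow. Proton transfer between enolate and product would then scramble the enolate position and lead to double alkylation.
 Fallback: it sets out from 22 and comes back at 28. 22 is condensed with 1,1-dimethylhydrazine (AcOH cat., EtOH) to the N,N-dimethylhydrazone F3. The azaenolate of F3 (LiN(i-Pr)2, 2.2 equiv, THF, −78 to 0 °C; the C6 alkoxide is carried along) is alkylated with 26 at the methyl carbon to the alkylated hydrazone F4. Aqueous CuCl2 buffered to pH 7 hydrolyses F4 to 28. Azaenolates do not equilibrate and alkylate cleanly on the less substituted side.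

3. **Step 12.** Slow closure of the eight-membered ring would let intermolecular metathesis take over and give oligomers.
 Fallback: it sets out from 17 and comes back at 18. The γ-hydroxy ketone 17 is closed with MeOH and PPTS to the 2-methoxytetrahydrofuran methyl ketal F5. In F5 the oxygen bridge holds C10 and C11 together, so metathesis of the anomer with the cyclopentenyl and vinyl groups cis closes a seven-membered oxacycle and gives the bridged methyl ketal F6; the other anomer is recycled by acid equilibration. Aqueous acetic acid then opens F6 to 18.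

4. **Step 21.** The methyl group may add to the other face of the carbonyl if the chelate is weak or adopts another conformation, which gives the C11 epimer.

Further compounds

F1 | step 16 | 11-O-triethylsilyl ether of 20, (1R,5R,6S,7S,11R)-6α,7α-epoxy-4,11-dimethyl-10-methylene-11-(triethylsilyloxy)-cis-bicyclo[6.3.0]undec-3-ene | C=C1CC[C@@](C)(O[Si](CC)(CC)CC)[C@H]2O[C@H]2[C@H]3C(C)=CC[C@@H]13
F2 | step 16 | 6-O-triethylsilyl ether of 22, (1R,5R,6S,7R)-7-acetyl-4-methyl-10-methylene-6-(triethylsilyloxy)-cis-bicyclo[5.3.0]dec-3-ene | C=C1CC[C@@H](C(C)=O)[C@@H](O[Si](CC)(CC)CC)[C@H]2C(C)=CC[C@@H]12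
F3 | step 20 | (E)-N,N-dimethylhydrazone of 22 | C=C1CC[C@@H](/C(C)=N/N(C)C)[C@@H](O)[C@H]2C(C)=CC[C@@H]12
F4 | step 20 | (E)-N,N-dimethylhydrazone of 28 | C=C1CC[C@@H](/C(CC[C@@H]3OC3(C)C)=N/N(C)C)[C@@H](O)[C@H]2C(C)=CC[C@@H]12
F5 | step 12 | 2-methoxy-5-methyl-2-[(1R,2R)-3-methyl-2-vinylcyclopent-3-en-1-yl]-5-vinyltetrahydrofuran, (5R), both anomers | COC1(CC[C@](C)(C=C)O1)[C@@H]1CC=C(C)[C@@H]1C=C
F6 | step 12 | bridged methyl ketal of 18 (10-methoxy-10α,11α-epoxy-4,11-dimethyl-cis-bicyclo[6.3.0]undeca-3,6-diene, locants of the text) | CO[C@@]12CC[C@@](C)(O1)/C=C\[C@H]3C(C)=CC[C@@H]23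
A1 | alternative 1 | 2,5-trans tetrahydrofuran-3-one with quaternary C11, C7 bearing vinyl and PMB-oxymethyl, C14 bearing the 2-acetoxyprop-2-yl group | C=C[C@H](COCc1ccc(OC)cc1)[C@]1(C)O[C@@H](C(C)(C)OC(C)=O)CC1=O
A2 | alternative 2 | cis-fused hydroazulene C4 tertiary alcohol with C10 exo-methylene, C6 triethylsilyl ether and the complete side ring | C=C1CC[C@@H]([C@@]2(C)CC[C@H](C(C)(C)OC(C)=O)O2)[C@@H](O[Si](CC)(CC)CC)[C@H]2[C@](C)(O)CC[C@@H]12
A3 | alternative 3 | cis-hydroazulen-10-one with C3=C4 methylcyclopentene and C6 tert-butyldimethylsilyl ether (C6 epimeric to the target) | O=C1CCC[C@H](O[Si](C)(C)C(C)(C)C)[C@H]2C(C)=CC[C@@H]12
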